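**Retrosynthetic overview**

1. The target comes from a fully protected sesquilignan by fluoride removal of two TBS ethers and hydrogenolysis of three phenolic benzyl ethers.
2. Key disconnection: the lactone CH2–aryl (ring B) bond, made late by an sp3–sp2 Negishi coupling of an iodomethyl lactone (ring A plus lactone, both lactone stereocentres) with an aryl bromide (rings B and C, anti-1,3-diol).
3. The aryl bromide comes from an auxiliary-controlled anti-aldol of a ring B arylacetyl imide with O-benzylvanillin; the arylacetic acid comes from Claisen rearrangement and oxidative cleavage on 4-bromoguaiacol.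
4. The iodomethyl lactone comes from trans-benzylation of the (R)-paraconic acid dianion, then CO2H → CH2OH → CH2I; paraconic acid comes from auxiliary-controlled hydroxymethylation of a succinate imide.
5. Ring formation: the three arenes come intact from catechol; the only ring built is the γ-butyrolactone, closed early (step 9) and carried through the coupling.

Assumption: the numbered starting materials are catechol and succinic anhydride; one- to three-carbon feedstocks (MeI, DMF, MeOH, s-trioxane, allyl bromide), protecting-group reagents and the oxazolidinone auxiliaries are treated as reagents and named on the reagent lines.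

The facial sense of the step 20 aldol is assigned from the chelated-enolate model, not from a remembered example; it should be confirmed on the first batch (see the risk note for step 20).

**Route**

Step 1
Reactants: 1 catechol
Product: 2 guaiacol (2-methoxyphenol)
Conditions: MeI (1.0 equiv), K2CO3 (1.0 equiv), acetone, reflux; NaOH extraction separates the phenol from veratrole
Reagents that add atoms: iodomethane, CI
Why: Williamson mono-O-methylation, where limiting MeI and the lower acidity of the mono-ether keep dimethylation minor.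

Step 2
Reactants: 2 guaiacol
Product: 3 4-bromo-2-methoxyphenol
Conditions: NBS (1.0 equiv), MeCN, 0 °C to rt
Reagents that add atoms: N-bromosuccinimide, O=C1CCC(=O)N1Br
Why: Electrophilic aromatic bromination, directed para to the free OH as the stronger donor.

Step 3
Reactants: 3 4-bromo-2-methoxyphenol
Product: 4 1-(benzyloxy)-4-bromo-2-methoxybenzene
Conditions: BnBr, K2CO3, DMF, 60 °C
Reagents that add atoms: benzyl bromide, BrCc1ccccc1
Why: Williamson etherification protects the phenol as a benzyl ether that survives all later basic, organometallic and oxidative steps.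

Step 4
Reactants: 4 1-(benzyloxy)-4-bromo-2-methoxybenzene
Product: 6 4-(benzyloxy)-3-methoxybenzaldehyde, via aryllithium 5 (not isolated)
Conditions: n-BuLi, THF, −78 °C; DMF, −78 °C to rt; H2O
Reagents that add atoms: N,N-dimethylformamide, CN(C)C=O; n-butyllithium, [Li]CCCC (lithium kept only in 5)
Why: Bromine–lithium exchange followed by Bouveault-type formylation places the aldehyde regiospecifically para to the benzyloxy group.

Step 5
Reactants: 6 4-(benzyloxy)-3-methoxybenzaldehyde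
Product: 7 [4-(benzyloxy)-3-methoxyphenyl]methanol
Conditions: NaBH4, MeOH, 0 °C
Reagents that add atoms: none
Why: Borohydride reduction of an aryl aldehyde to the benzylic alcohol.

Step 6
Reactants: 7 [4-(benzyloxy)-3-methoxyphenyl]methanol
Product: 8 1-(benzyloxy)-4-(bromomethyl)-2-methoxybenzene
Conditions: PBr3, Et2O, 0 °C; used without storage
Reagents that add atoms: phosphorus tribromide, BrP(Br)Br
Why: Conversion of an electron-rich benzylic alcohol into the bromide through its phosphite ester.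

Step 7
Reactants: 9 succinic anhydride
Product: 10 4-methoxy-4-oxobutanoic acid (monomethyl succinate)
Conditions: MeOH, reflux
Reagents that add atoms: methanol, CO
Why: Alcoholysis of a cyclic anhydride gives the half-ester and so differentiates the two carboxyl groups.

Step 8
Reactants: 10 4-methoxy-4-oxobutanoic acid
Product: 12 methyl 4-[(4S)-4-benzyl-2-oxo-1,3-oxazolidin-3-yl]-4-oxobutanoate, via mixed anhydride 11 (not isolated)
Conditions: Et3N, PivCl, THF, −20 °C; then LiCl, (S)-4-benzyl-2-oxazolidinone, −20 °C to rt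
Reagents that add atoms: (S)-4-benzyl-2-oxazolidinone, O=C1N[C@@H](Cc2ccccc2)CO1; pivaloyl chloride, CC(C)(C)C(Cl)=O (atoms kept only in 11)
Why: Mixed-anhydride N-acylation of the Evans auxiliary, with attack at the less hindered succinyl carbonyl.

Step 9
Reactants: 12 methyl 4-[(4S)-4-benzyl-2-oxo-1,3-oxazolidin-3-yl]-4-oxobutanoate
Product: 15 (4S)-4-benzyl-3-{[(3R)-5-oxooxolan-3-yl]carbonyl}-1,3-oxazolidin-2-one, via titanium enolate 13 (not isolated), via hydroxy ester 14 (not isolated)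
Conditions: TiCl4 (1.05 equiv), i-Pr2NEt (1.1 equiv), CH2Cl2, 0 °C; s-trioxane (0.4 equiv), TiCl4 (1.05 equiv), 0 °C; aq. NH4Cl; then TsOH·H2O (5 mol%), toluene, 50 °C
Reagents that add atoms: s-trioxane, C1OCOCO1 (one CH2O unit); titanium tetrachloride, Cl[Ti](Cl)(Cl)Cl (atoms kept only in 13)
Why: Evans titanium-enolate hydroxymethylation, in which the chelated Z-enolate of the more acidic imide takes formaldehyde on the face away from the auxiliary benzyl to set the (R) centre, followed by acid-catalysed lactonisation of the γ-hydroxy ester.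

Step 10
Reactants: 15 (4S)-4-benzyl-3-{[(3R)-5-oxooxolan-3-yl]carbonyl}-1,3-oxazolidin-2-one
Product: 17 (3R)-5-oxooxolane-3-carboxylic acid ((R)-paraconic acid), via peroxy acid 16 (not isolated)
Conditions: LiOH, H2O2, THF/H2O, 0 °C; Na2SO3; HCl to pH 1; continuous EtOAc extraction
Reagents that add atoms: hydrogen peroxide, OO
Why: Hydroperoxide cleavage of the exocyclic imide carbonyl removes the auxiliary without touching the stereocentre, and acidification recloses any opened γ-lactone.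

Step 11
Reactants: 17 (3R)-5-oxooxolane-3-carboxylic acid; 8 1-(benzyloxy)-4-(bromomethyl)-2-methoxybenzene
Product: 19 (3R,4R)-4-[4-(benzyloxy)-3-methoxybenzyl]-5-oxooxolane-3-carboxylic acid (trans), via dilithium enolate 18 (not isolated)
Conditions: LiN(SiMe3)2 (2.2 equiv), THF, −78 °C; then 8, −78 to −20 °C; 1 M HCl
Reagents that add atoms: lithium bis(trimethylsilyl)amide, [Li]N([Si](C)(C)C)[Si](C)(C)C (lithium kept only in 18)
Why: Lactone enolate alkylation of the carboxylate–enolate dianion, where the benzylic bromide enters trans to the neighbouring carboxylate (1,2-induction on the five-membered ring) and sets the (R) benzyl centre.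

Step 12
Reactants: 19 (3R,4R)-4-[4-(benzyloxy)-3-methoxybenzyl]-5-oxooxolane-3-carboxylic acid
Product: 20 (3R,4S)-3-[4-(benzyloxy)-3-methoxybenzyl]-4-(hydroxymethyl)oxolan-2-one
Conditions: BH3·SMe2, THF, 0 °C to rt; MeOH quench
Reagents that add atoms: none
Why: Chemoselective borane reduction of a carboxylic acid in the presence of a lactone, with no bond to a stereocentre broken (the 4S label is only a priority change).

Step 13
Reactants: 20 (3R,4S)-3-[4-(benzyloxy)-3-methoxybenzyl]-4-(hydroxymethyl)oxolan-2-one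
Product: 21 (3R,4R)-3-[4-(benzyloxy)-3-methoxybenzyl]-4-(iodomethyl)oxolan-2-one
Conditions: PPh3, I2, imidazole, CH2Cl2, 0 °C to rt
Reagents that add atoms: iodine, II
Why: Appel-type iodination of the primary alcohol under near-neutral conditions, which avoid acyl migration of the hydroxymethyl lactone.

Step 14
Reactants: 3 4-bromo-2-methoxyphenol
Product: 22 4-bromo-2-methoxy-1-(prop-2-en-1-yloxy)benzene
Conditions: allyl bromide, K2CO3, acetone, reflux
Reagents that add atoms: allyl bromide, C=CCBr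
Why: Williamson O-allylation sets up the sigmatropic transfer of a C3 unit to the ring.

Step 15
Reactants: 22 4-bromo-2-methoxy-1-(prop-2-en-1-yloxy)benzene
Product: 23 4-bromo-2-methoxy-6-(prop-2-en-1-yl)phenol
Conditions: N,N-diethylaniline, 200 °C
Reagents that add atoms: none
Why: Aromatic Claisen rearrangement delivers the allyl group to the only free ortho position, the future side-chain carbon of ring B.

Step 16
Reactants: 23 4-bromo-2-methoxy-6-(prop-2-en-1-yl)phenol
Product: 24 1-(benzyloxy)-4-bromo-2-methoxy-6-(prop-2-en-1-yl)benzene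
Conditions: BnBr, K2CO3, DMF, 60 °C
Reagents that add atoms: benzyl bromide, BrCc1ccccc1
Why: Williamson benzylation of the hindered phenol before the oxidative steps.

Step 17
Reactants: 24 1-(benzyloxy)-4-bromo-2-methoxy-6-(prop-2-en-1-yl)benzene
Product: 26 [2-(benzyloxy)-5-bromo-3-methoxyphenyl]acetaldehyde, via diol 25 (not isolated)
Conditions: OsO4 (2 mol%), NaIO4 (4 equiv), 2,6-lutidine, dioxane/H2O 3:1, rt
Reagents that add atoms: sodium periodate, [Na+].[O-]I(=O)(=O)=O (terminal oxidant; the carbonyl oxygen arrives by way of OsO4)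
Why: Lemieux–Johnson dihydroxylation and glycol cleavage removes the terminal carbon without attacking the electron-rich arene.

Step 18
Reactants: 26 [2-(benzyloxy)-5-bromo-3-methoxyphenyl]acetaldehyde
Product: 27 [2-(benzyloxy)-5-bromo-3-methoxyphenyl]acetic acid
Conditions: NaClO2, NaH2PO4, 2-methyl-2-butene, t-BuOH/H2O, rt
Reagents that add atoms: sodium chlorite, [Na+].[O-]Cl=O
Why: Pinnick oxidation of the aldehyde to the acid, with the alkene scavenger protecting the arene from hypochlorite.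

Step 19
Reactants: 27 [2-(benzyloxy)-5-bromo-3-methoxyphenyl]acetic acid
Product: 29 (4R)-4-benzyl-3-{[2-(benzyloxy)-5-bromo-3-methoxyphenyl]acetyl}-1,3-oxazolidin-2-one, via mixed anhydride 28 (not isolated)
Conditions: Et3N, PivCl, THF, −20 °C; then LiCl, (R)-4-benzyl-2-oxazolidinone, −20 °C to rt
Reagents that add atoms: (R)-4-benzyl-2-oxazolidinone, O=C1N[C@H](Cc2ccccc2)CO1; pivaloyl chloride, CC(C)(C)C(Cl)=O (atoms kept only in 28)
Why: Mixed-anhydride N-acylation installs the auxiliary that controls the side-chain stereodiad.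

Step 20
Reactants: 29 (4R)-4-benzyl-3-{[2-(benzyloxy)-5-bromo-3-methoxyphenyl]acetyl}-1,3-oxazolidin-2-one; 6 4-(benzyloxy)-3-methoxybenzaldehyde
Product: 31 (4R)-4-benzyl-3-{(2S,3R)-2-[2-(benzyloxy)-5-bromo-3-methoxyphenyl]-3-[4-(benzyloxy)-3-methoxyphenyl]-3-hydroxypropanoyl}-1,3-oxazolidin-2-one, via silyl ether 30 (not isolated)
Conditions: MgCl2 (20 mol%), Et3N (2 equiv), Me3SiCl (1.5 equiv), EtOAc, rt, 24 h; then aq. citric acid, THF, 0 °C
Reagents that add atoms: chlorotrimethylsilane, C[Si](C)(C)Cl (atoms kept only in 30)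
Why: Evans magnesium-halide-catalysed direct anti-aldol, in which the magnesium-chelated Z-enolate is attacked on the face away from the auxiliary benzyl through a boat transition state with silyl trapping of the aldolate, setting the 2S centre and the anti 3R carbinol.

Step 21
Reactants: 31 (4R)-4-benzyl-3-{(2S,3R)-2-[2-(benzyloxy)-5-bromo-3-methoxyphenyl]-3-[4-(benzyloxy)-3-methoxyphenyl]-3-hydroxypropanoyl}-1,3-oxazolidin-2-one
Product: 32 (1R,2R)-2-[2-(benzyloxy)-5-bromo-3-methoxyphenyl]-1-[4-(benzyloxy)-3-methoxyphenyl]propane-1,3-diol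
Conditions: LiBH4, THF, 0 °C to rt
Reagents that add atoms: none
Why: Reductive cleavage of the N-acyl oxazolidinone gives the primary alcohol without epimerisation (C2 becomes R only through the priority change) and leaves the aryl bromide intact.

Step 22
Reactants: 32 (1R,2R)-2-[2-(benzyloxy)-5-bromo-3-methoxyphenyl]-1-[4-(benzyloxy)-3-methoxyphenyl]propane-1,3-diol
Product: 33 (1R,2R)-2-[2-(benzyloxy)-5-bromo-3-methoxyphenyl]-1-[4-(benzyloxy)-3-methoxyphenyl]-1,3-bis[(tert-butyldimethylsilyl)oxy]propane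
Conditions: TBSOTf (2.5 equiv), 2,6-lutidine, CH2Cl2, 0 °C
Reagents that add atoms: tert-butyldimethylsilyl trifluoromethanesulfonate, CC(C)(C)[Si](C)(C)OS(=O)(=O)C(F)(F)F
Why: Base-buffered silylation masks both hydroxyls, including the acid-labile electron-rich benzylic one, against the organozinc reagent.

Step 23
Reactants: 21 (3R,4R)-3-[4-(benzyloxy)-3-methoxybenzyl]-4-(iodomethyl)oxolan-2-one; 33 (1R,2R)-2-[2-(benzyloxy)-5-bromo-3-methoxyphenyl]-1-[4-(benzyloxy)-3-methoxyphenyl]-1,3-bis[(tert-butyldimethylsilyl)oxy]propane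
Product: 35 (3R,4R)-3-[4-(benzyloxy)-3-methoxybenzyl]-4-{4-(benzyloxy)-3-[(1R,2R)-1-[4-(benzyloxy)-3-methoxyphenyl]-1,3-bis[(tert-butyldimethylsilyl)oxy]propan-2-yl]-5-methoxybenzyl}oxolan-2-one, via alkylzinc iodide 34 (not isolated)
Conditions: Zn dust (I2-activated, 3 equiv), DMF, rt, 1 h, 21 in 1.3-fold excess; decant; then 33, Pd2(dba)3 (2.5 mol%), SPhos (10 mol%), DMF, 50 °C
Reagents that add atoms: zinc, [Zn] (kept only in 34)
Why: Negishi sp3–sp2 cross-coupling, where the primary alkylzinc has no β-leaving group and tolerates the lactone, the aryl bromide is unhindered, and no stereocentre is touched.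

Step 24
Reactants: 35 the bis-silyl tris-benzyl coupling product
Product: 36 (3R,4R)-3-[4-(benzyloxy)-3-methoxybenzyl]-4-{4-(benzyloxy)-3-[(1R,2R)-1-[4-(benzyloxy)-3-methoxyphenyl]-1,3-dihydroxypropan-2-yl]-5-methoxybenzyl}oxolan-2-one
Conditions: Bu4NF, AcOH (1:1), THF, rt to 40 °C
Reagents that add atoms: none
Why: Buffered fluoride desilylation frees the diol while the phenols are still benzylated, so no quinone methide or acid-induced cyclisation to the dihydrobenzofuran can occur.

Step 25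
Reactants: 36 the tris-benzyl ether diol
Product: 37 (3R,4R)-4-{4-hydroxy-3-[(1R,2R)-1,3-dihydroxy-1-(4-hydroxy-3-methoxyphenyl)propan-2-yl]-5-methoxybenzyl}-3-(4-hydroxy-3-methoxybenzyl)oxolan-2-one (CNP0109231.2)
Conditions: H2 (1 atm), 10% Pd/C, EtOAc/EtOH, rt, stopped at full conversion
Reagents that add atoms: none
Why: Neutral catalytic hydrogenolysis cleaves the three aryl benzyl ethers much faster than the secondary benzylic C–O bond and leaves all four stereocentres untouched.

**Compound list**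

1 | catechol | Oc1ccccc1O | starting material
2 | guaiacol | COc1ccccc1O | intermediate
3 | 4-bromo-2-methoxyphenol | COc1cc(Br)ccc1O | intermediate
4 | 1-(benzyloxy)-4-bromo-2-methoxybenzene | COc1cc(Br)ccc1OCc1ccccc1 | intermediate
5 | [4-(benzyloxy)-3-methoxyphenyl]lithium | COc1cc([Li])ccc1OCc1ccccc1 | intermediate
6 | 4-(benzyloxy)-3-methoxybenzaldehyde | COc1cc(C=O)ccc1OCc1ccccc1 | intermediate
7 | [4-(benzyloxy)-3-methoxyphenyl]methanol | COc1cc(CO)ccc1OCc1ccccc1 | intermediate
8 | 1-(benzyloxy)-4-(bromomethyl)-2-methoxybenzene | COc1cc(CBr)ccc1OCc1ccccc1 | intermediate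
9 | succinic anhydride | O=C1CCC(=O)O1 | starting material
10 | 4-methoxy-4-oxobutanoic acid | COC(=O)CCC(=O)O | intermediate
11 | 4-methoxy-4-oxobutanoic pivalic anhydride | COC(=O)CCC(=O)OC(=O)C(C)(C)C | intermediate
12 | methyl 4-[(4S)-4-benzyl-2-oxo-1,3-oxazolidin-3-yl]-4-oxobutanoate | COC(=O)CCC(=O)N1C(=O)OC[C@@H]1Cc1ccccc1 | intermediate
13 | trichlorotitanium Z-enolate of 12 | COC(=O)C/C=C(\O[Ti](Cl)(Cl)Cl)N1C(=O)OC[C@@H]1Cc1ccccc1 | intermediate
14 | methyl (3R)-4-[(4S)-4-benzyl-2-oxo-1,3-oxazolidin-3-yl]-3-(hydroxymethyl)-4-oxobutanoate | COC(=O)C[C@H](CO)C(=O)N1C(=O)OC[C@@H]1Cc1ccccc1 | intermediate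
15 | (4S)-4-benzyl-3-{[(3R)-5-oxooxolan-3-yl]carbonyl}-1,3-oxazolidin-2-one | O=C1C[C@H](CO1)C(=O)N1C(=O)OC[C@@H]1Cc1ccccc1 | intermediate
16 | (3R)-5-oxooxolane-3-carboperoxoic acid | O=C1C[C@H](CO1)C(=O)OO | intermediate
17 | (3R)-5-oxooxolane-3-carboxylic acid | O=C1C[C@H](CO1)C(=O)O | intermediate
18 | dilithium enolate–carboxylate of 17 | [Li]OC1=C[C@H](CO1)C(=O)O[Li] | intermediate
19 | (3R,4R)-4-[4-(benzyloxy)-3-methoxybenzyl]-5-oxooxolane-3-carboxylic acid | COc1cc(C[C@H]2C(=O)OC[C@@H]2C(=O)O)ccc1OCc1ccccc1 | intermediate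
20 | (3R,4S)-3-[4-(benzyloxy)-3-methoxybenzyl]-4-(hydroxymethyl)oxolan-2-one | COc1cc(C[C@H]2C(=O)OC[C@@H]2CO)ccc1OCc1ccccc1 | intermediate
21 | (3R,4R)-3-[4-(benzyloxy)-3-methoxybenzyl]-4-(iodomethyl)oxolan-2-one | COc1cc(C[C@H]2C(=O)OC[C@@H]2CI)ccc1OCc1ccccc1 | intermediate
22 | 4-bromo-2-methoxy-1-(prop-2-en-1-yloxy)benzene | COc1cc(Br)ccc1OCC=C | intermediate
23 | 4-bromo-2-methoxy-6-(prop-2-en-1-yl)phenol | COc1cc(Br)cc(CC=C)c1O | intermediate
24 | 1-(benzyloxy)-4-bromo-2-methoxy-6-(prop-2-en-1-yl)benzene | COc1cc(Br)cc(CC=C)c1OCc1ccccc1 | intermediate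
25 | 3-[2-(benzyloxy)-5-bromo-3-methoxyphenyl]propane-1,2-diol (racemic) | COc1cc(Br)cc(CC(O)CO)c1OCc1ccccc1 | intermediate
26 | [2-(benzyloxy)-5-bromo-3-methoxyphenyl]acetaldehyde | COc1cc(Br)cc(CC=O)c1OCc1ccccc1 | intermediate
27 | [2-(benzyloxy)-5-bromo-3-methoxyphenyl]acetic acid | COc1cc(Br)cc(CC(=O)O)c1OCc1ccccc1 | intermediate
28 | [2-(benzyloxy)-5-bromo-3-methoxyphenyl]acetic pivalic anhydride | COc1cc(Br)cc(CC(=O)OC(=O)C(C)(C)C)c1OCc1ccccc1 | intermediate
29 | (4R)-4-benzyl-3-{[2-(benzyloxy)-5-bromo-3-methoxyphenyl]acetyl}-1,3-oxazolidin-2-one | COc1cc(Br)cc(CC(=O)N2C(=O)OC[C@H]2Cc2ccccc2)c1OCc1ccccc1 | intermediate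
30 | trimethylsilyl ether of 31 | COc1cc(Br)cc([C@H](C(=O)N2C(=O)OC[C@H]2Cc2ccccc2)[C@@H](O[Si](C)(C)C)c2ccc(OCc3ccccc3)c(OC)c2)c1OCc1ccccc1 | intermediate
31 | (4R)-4-benzyl-3-{(2S,3R)-2-[2-(benzyloxy)-5-bromo-3-methoxyphenyl]-3-[4-(benzyloxy)-3-methoxyphenyl]-3-hydroxypropanoyl}-1,3-oxazolidin-2-one | COc1cc(Br)cc([C@H](C(=O)N2C(=O)OC[C@H]2Cc2ccccc2)[C@@H](O)c2ccc(OCc3ccccc3)c(OC)c2)c1OCc1ccccc1 | intermediate
32 | (1R,2R)-2-[2-(benzyloxy)-5-bromo-3-methoxyphenyl]-1-[4-(benzyloxy)-3-methoxyphenyl]propane-1,3-diol | COc1cc(Br)cc([C@H](CO)[C@@H](O)c2ccc(OCc3ccccc3)c(OC)c2)c1OCc1ccccc1 | intermediate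
33 | (1R,2R)-2-[2-(benzyloxy)-5-bromo-3-methoxyphenyl]-1-[4-(benzyloxy)-3-methoxyphenyl]-1,3-bis[(tert-butyldimethylsilyl)oxy]propane | COc1cc(Br)cc([C@H](CO[Si](C)(C)C(C)(C)C)[C@@H](O[Si](C)(C)C(C)(C)C)c2ccc(OCc3ccccc3)c(OC)c2)c1OCc1ccccc1 | intermediate
34 | iodo{[(3R,4R)-4-[4-(benzyloxy)-3-methoxybenzyl]-5-oxooxolan-3-yl]methyl}zinc | COc1cc(C[C@H]2C(=O)OC[C@@H]2C[Zn]I)ccc1OCc1ccccc1 | intermediate
35 | (3R,4R)-3-[4-(benzyloxy)-3-methoxybenzyl]-4-{4-(benzyloxy)-3-[(1R,2R)-1-[4-(benzyloxy)-3-methoxyphenyl]-1,3-bis[(tert-butyldimethylsilyl)oxy]propan-2-yl]-5-methoxybenzyl}oxolan-2-one | COc1cc(C[C@H]2C(=O)OC[C@@H]2Cc2cc(OC)c(OCc3ccccc3)c([C@H](CO[Si](C)(C)C(C)(C)C)[C@@H](O[Si](C)(C)C(C)(C)C)c3ccc(OCc4ccccc4)c(OC)c3)c2)ccc1OCc1ccccc1 | intermediate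
36 | (3R,4R)-3-[4-(benzyloxy)-3-methoxybenzyl]-4-{4-(benzyloxy)-3-[(1R,2R)-1-[4-(benzyloxy)-3-methoxyphenyl]-1,3-dihydroxypropan-2-yl]-5-methoxybenzyl}oxolan-2-one | COc1cc(C[C@H]2C(=O)OC[C@@H]2Cc2cc(OC)c(OCc3ccccc3)c([C@H](CO)[C@@H](O)c3ccc(OCc4ccccc4)c(OC)c3)c2)ccc1OCc1ccccc1 | intermediate
37 | (3R,4R)-4-{4-hydroxy-3-[(1R,2R)-1,3-dihydroxy-1-(4-hydroxy-3-methoxyphenyl)propan-2-yl]-5-methoxybenzyl}-3-(4-hydroxy-3-methoxybenzyl)oxolan-2-one | COc1cc(C[C@H]2C(=O)OC[C@@H]2Cc2cc(OC)c(O)c([C@H](CO)[C@@H](O)c3ccc(O)c(OC)c3)c2)ccc1O | target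

**Step count and risk**

Total steps: 25. Longest linear sequence: 14 (steps 1, 2, 14 to 25).

Most likely to fail, with fallbacks:

Step 20 (anti-aldol). The arylacetyl imide carries an ortho-benzyloxy aryl group, the aldehyde is electron-rich, and the anti sense rests on the chelated boat model; if reactivity is poor or the major adduct is the wrong isomer, the two centres are set separately instead. The fallback sets out from acid 27 and comes back at 33. Acid 27 is acylated through anhydride 28 onto (S)-4-benzyl-2-oxazolidinone to give (4S)-4-benzyl-3-{[2-(benzyloxy)-5-bromo-3-methoxyphenyl]acetyl}-1,3-oxazolidin-2-one F1. Soft enolisation with TiCl4 and i-Pr2NEt gives its trichlorotitanium Z-enolate F2, which is hydroxymethylated with s-trioxane and TiCl4 on the face away from the auxiliary benzyl to give the (2R)-3-hydroxy-2-arylpropanoyl imide F3. TBSCl and imidazole give the silyl ether F4, and LiBH4 then gives (2S)-2-aryl-3-silyloxypropan-1-ol F5. Dess–Martin periodinane gives the (2R)-2-aryl-3-silyloxypropanal F6, used at once because α-aryl aldehydes racemise. Addition of aryllithium 5 at −78 °C under Felkin–Anh control (aryl as the large group) gives the (1R,2R)-anti mono-silyl diol F7, and TBSOTf with 2,6-lutidine converts it into 33.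

Step 23 (Negishi coupling). Zinc insertion next to the lactone or the coupling with the electron-rich bromide may be sluggish; the polarity is then reversed so that no alkylzinc has to be made. The fallback sets out from 33 and comes back at 35. Bromide 33 undergoes bromine–lithium exchange with n-BuLi at −78 °C to give the aryllithium F8, which ZnCl2 converts into the arylzinc chloride F9. This is coupled with the primary alkyl iodide 21 under alkyl-electrophile Negishi conditions (Pd2(dba)3, tricyclopentylphosphine, N-methylimidazole, THF/NMP, 80 °C) to give 35.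

Step 11 (dianion benzylation). The small, water-soluble acid 17 may alkylate in low yield or with poor trans selectivity as its dilithium salt; the alkylation is then run on a neutral silyl ether. The fallback sets out from 17 and comes back at 20. Borane reduction of 17 gives (4S)-4-(hydroxymethyl)oxolan-2-one F10, which is silylated at once with TBDPSCl and imidazole (acyl migration would racemise it) to give (4R)-4-{[(tert-butyldiphenylsilyl)oxy]methyl}oxolan-2-one F11. LiN(SiMe3)2 at −78 °C gives the lithium enolate F12, which is alkylated by bromide 8 trans to the silyloxymethyl group to give the (3R,4R)-3-benzyl-4-(silyloxymethyl) lactone F13. Bu4NF with AcOH then gives 20.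

**Further compounds**

F1 | step 20 | (4S)-4-benzyl-3-{[2-(benzyloxy)-5-bromo-3-methoxyphenyl]acetyl}-1,3-oxazolidin-2-one | COc1cc(Br)cc(CC(=O)N2C(=O)OC[C@@H]2Cc2ccccc2)c1OCc1ccccc1
F2 | step 20 | trichlorotitanium Z-enolate of F1 | COc1cc(Br)cc(/C=C(\O[Ti](Cl)(Cl)Cl)N2C(=O)OC[C@@H]2Cc2ccccc2)c1OCc1ccccc1
F3 | step 20 | (4S)-4-benzyl-3-{(2R)-2-[2-(benzyloxy)-5-bromo-3-methoxyphenyl]-3-hydroxypropanoyl}-1,3-oxazolidin-2-one | COc1cc(Br)cc([C@H](CO)C(=O)N2C(=O)OC[C@@H]2Cc2ccccc2)c1OCc1ccccc1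
F4 | step 20 | (4S)-4-benzyl-3-{(2R)-2-[2-(benzyloxy)-5-bromo-3-methoxyphenyl]-3-[(tert-butyldimethylsilyl)oxy]propanoyl}-1,3-oxazolidin-2-one | COc1cc(Br)cc([C@H](CO[Si](C)(C)C(C)(C)C)C(=O)N2C(=O)OC[C@@H]2Cc2ccccc2)c1OCc1ccccc1
F5 | step 20 | (2S)-2-[2-(benzyloxy)-5-bromo-3-methoxyphenyl]-3-[(tert-butyldimethylsilyl)oxy]propan-1-ol | COc1cc(Br)cc([C@H](CO[Si](C)(C)C(C)(C)C)CO)c1OCc1ccccc1
F6 | step 20 | (2R)-2-[2-(benzyloxy)-5-bromo-3-methoxyphenyl]-3-[(tert-butyldimethylsilyl)oxy]propanal | COc1cc(Br)cc([C@H](CO[Si](C)(C)C(C)(C)C)C=O)c1OCc1ccccc1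
F7 | step 20 | (1R,2R)-2-[2-(benzyloxy)-5-bromo-3-methoxyphenyl]-1-[4-(benzyloxy)-3-methoxyphenyl]-3-[(tert-butyldimethylsilyl)oxy]propan-1-ol | COc1cc(Br)cc([C@H](CO[Si](C)(C)C(C)(C)C)[C@@H](O)c2ccc(OCc3ccccc3)c(OC)c2)c1OCc1ccccc1
F8 | step 23 | aryllithium from 33 (lithium in place of bromine) | COc1cc([Li])cc([C@H](CO[Si](C)(C)C(C)(C)C)[C@@H](O[Si](C)(C)C(C)(C)C)c2ccc(OCc3ccccc3)c(OC)c2)c1OCc1ccccc1
F9 | step 23 | arylzinc chloride from 33 (ZnCl in place of bromine) | COc1cc([Zn]Cl)cc([C@H](CO[Si](C)(C)C(C)(C)C)[C@@H](O[Si](C)(C)C(C)(C)C)c2ccc(OCc3ccccc3)c(OC)c2)c1OCc1ccccc1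
F10 | step 11 | (4S)-4-(hydroxymethyl)oxolan-2-one | O=C1C[C@H](CO1)CO
F11 | step 11 | (4R)-4-{[(tert-butyldiphenylsilyl)oxy]methyl}oxolan-2-one | O=C1C[C@H](CO1)CO[Si](c1ccccc1)(c1ccccc1)C(C)(C)C
F12 | step 11 | lithium enolate of F11 | [Li]OC1=C[C@H](CO1)CO[Si](c1ccccc1)(c1ccccc1)C(C)(C)C
F13 | step 11 | (3R,4R)-3-[4-(benzyloxy)-3-methoxybenzyl]-4-{[(tert-butyldiphenylsilyl)oxy]methyl}oxolan-2-one | COc1cc(C[C@H]2C(=O)OC[C@@H]2CO[Si](c2ccccc2)(c2ccccc2)C(C)(C)C)ccc1OCc1ccccc1
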